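**Strategy.** The route rests on disconnecting the bond between the furanone ketone carbon (C1) and the furanone CH carbon (C2), which lies in both the five-membered furanone and the ten-membered carbocycle, as an acetylide–aldehyde bond: C2≡C3 is an alkyne at the oxidation level of the furanone enol ether. A Nozaki–Hiyama–Kishi iodoalkyne–aldehyde addition closes the ten-membered ring in one operation. Its precursor is a seco iodoalkyne aldehyde that already carries the trans methylene lactone, the Z-C4=C5 alkene and an O9/O10 acetonide, which fold it. Oxidation and 5-endo attack of O10 on C3 then bridge the ring as the furanone. C9/C10 come from L-glyceraldehyde by relay; C8, C7 and C6 follow by substrate control.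

Key step: step 17

Remark on the chemistry: atoms are numbered as in germacranolides (C1 ketone, C2 furanone CH, C3 furanone C–O carbon, C4=C5 the Z-alkene with C15 on C4, C6 lactone carbinol, C7, C8 hydroxyl carbon, C9 ester carbon, C10 quaternary carbon with C14, C11–C13 the methylene lactone, On the oxygen on Cn); compounds 1, 2 and 36 are assumed to be purchased.

## Route

Step 1
Reactants: 1 (4S)-2,2-dimethyl-1,3-dioxolane-4-carbaldehyde; 2 ethyl 2-[bis(2,2,2-trifluoroethoxy)phosphoryl]propanoate
Product: 3 ethyl (2Z)-3-[(4R)-2,2-dimethyl-1,3-dioxolan-4-yl]-2-methylprop-2-enoate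
Conditions: 2, KN(SiMe3)2, 18-crown-6, THF, −78 °C; then 1
Reagents that add atoms: none
Why: Still–Gennari olefination, in which the bis(trifluoroethyl) phosphonate should collapse kinetically to the Z-trisubstituted enoate (ester cis to the dioxolane, as the later erythro C9/C10 diol requires) without creating a stereocentre.

Step 2
Reactants: 3 ethyl (2Z)-3-[(4R)-2,2-dimethyl-1,3-dioxolan-4-yl]-2-methylprop-2-enoate
Product: 4 ethyl (2S,3S)-3-[(4S)-2,2-dimethyl-1,3-dioxolan-4-yl]-2,3-dihydroxy-2-methylpropanoate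
Conditions: OsO4 (2 mol%), N-methylmorpholine N-oxide, acetone/H2O, 0 °C to rt
Reagents that add atoms: N-methylmorpholine N-oxide (C[N+]1([O-])CCOCC1); water (O)
Why: Upjohn syn-dihydroxylation, in which osmium tetroxide should add to the A(1,3)-minimised conformer of the Z-alkene anti to the allylic C–O bond (empirical rule for osmylation of allylic ethers), so that C9 and C10 are set together, erythro to the dioxolane oxygen.

Step 3
Reactants: 4 ethyl (2S,3S)-3-[(4S)-2,2-dimethyl-1,3-dioxolan-4-yl]-2,3-dihydroxy-2-methylpropanoate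
Product: 5 ethyl (4S,5S)-5-[(4S)-2,2-dimethyl-1,3-dioxolan-4-yl]-2,2,4-trimethyl-1,3-dioxolane-4-carboxylate
Conditions: 2,2-dimethoxypropane, camphorsulfonic acid (cat.), acetone, rt
Reagents that add atoms: 2,2-dimethoxypropane (COC(C)(C)OC)
Why: acid-catalysed acetonide formation (transketalisation) on the secondary/tertiary diol, which ties O9 and O10 into a ring for the later Felkin–Anh control and regiocontrol and touches no stereocentre.

Step 4
Reactants: 5 ethyl (4S,5S)-5-[(4S)-2,2-dimethyl-1,3-dioxolan-4-yl]-2,2,4-trimethyl-1,3-dioxolane-4-carboxylate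
Product: 6 [(4R,5S)-5-[(4S)-2,2-dimethyl-1,3-dioxolan-4-yl]-2,2,4-trimethyl-1,3-dioxolan-4-yl]methanol
Conditions: LiAlH4, THF, 0 °C
Reagents that add atoms: none
Why: hydride reduction of the ester to the neopentyl primary alcohol (future C1), to which ketals and stereocentres are inert.

Step 5
Reactants: 6 [(4R,5S)-5-[(4S)-2,2-dimethyl-1,3-dioxolan-4-yl]-2,2,4-trimethyl-1,3-dioxolan-4-yl]methanol
Product: 9 lactol (3aR,6aR)-2,2,6a-trimethyltetrahydrofuro[3,4-d][1,3]dioxol-4-ol (both anomers), via triol 7 (not isolated), via hydroxy aldehyde 8 (not isolated)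
Conditions: H5IO6, EtOAc, rt
Reagents that add atoms: none
Why: periodic acid should hydrolyse the less hindered terminal acetonide and cleave the freed 1,2-diol (Malaprade glycol cleavage), so that the sacrificial glyceraldehyde carbon leaves as formaldehyde and the aldehyde (future C8) is trapped by the cis primary hydroxyl as the lactol, with C9 and C10 unaffected.

Step 6
Reactants: 10 2,2-dimethoxyacetaldehyde; 11 methyl acrylate
Product: 12 methyl 3-hydroxy-4,4-dimethoxy-2-methylidenebutanoate (racemic)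
Conditions: DABCO (0.5 equiv), 1,4-dioxane/H2O, rt
Reagents that add atoms: none
Why: Morita–Baylis–Hillman reaction; the carbinol centre formed is racemic and is erased in step 7.

Step 7
Reactants: 12 methyl 3-hydroxy-4,4-dimethoxy-2-methylidenebutanoate
Product: 13 methyl (2Z)-2-(bromomethyl)-4,4-dimethoxybut-2-enoate
Conditions: N-bromosuccinimide, Me2S, CH2Cl2, 0 °C to rt
Reagents that add atoms: N-bromosuccinimide (O=C1CCC(=O)N1Br)
Why: Corey–Kim-type activation of the hydroxyl and SN2' delivery of bromide should give the conjugated allylic bromide as its preferred Z isomer (CH2Br cis to the acetal carbon).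

Step 8
Reactants: 9 lactol (3aR,6aR)-2,2,6a-trimethyltetrahydrofuro[3,4-d][1,3]dioxol-4-ol; 13 methyl (2Z)-2-(bromomethyl)-4,4-dimethoxybut-2-enoate
Product: 15 methyl (3R,4S)-3-(dimethoxymethyl)-4-hydroxy-4-[(4S,5R)-5-(hydroxymethyl)-2,2,5-trimethyl-1,3-dioxolan-4-yl]-2-methylidenebutanoate, via allylindium species 14 (not isolated)
Conditions: indium powder, THF/H2O (1:1), rt
Reagents that add atoms: none
Why: indium-mediated Barbier 2-(alkoxycarbonyl)allylation of the aldehyde in equilibrium with the lactol, in which the Z-allylindium should react at its γ-carbon through a chair transition state (syn relationship of C8–OH and the C7 acetal branch) and attack anti to the α-C–O bond of the rigid dioxolane (Felkin–Anh), so that C7 and C8 are set in one event from C9.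

Step 9
Reactants: 15 methyl (3R,4S)-3-(dimethoxymethyl)-4-hydroxy-4-[(4S,5R)-5-(hydroxymethyl)-2,2,5-trimethyl-1,3-dioxolan-4-yl]-2-methylidenebutanoate
Product: 17 bis-silyl aldehyde (methyl (3R,4S)-3-formyl-2-methylidenebutanoate with TBS ethers on O8 and O1), via bis-silyl acetal 16 (not isolated)
Conditions: TBSOTf, 2,6-lutidine, CH2Cl2, −78 to 0 °C; then TESOTf, 2,4,6-collidine, 0 °C; then H2O
Reagents that add atoms: tert-butyldimethylsilyl trifluoromethanesulfonate (CC(C)(C)[Si](C)(C)OS(=O)(=O)C(F)(F)F); water (O)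
Why: silyl triflate silylation of both hydroxyls, then chemoselective cleavage of the dimethyl acetal by a silyl triflate and a pyridine base through a pyridinium intermediate that water converts into the aldehyde, a method that spares ketals and silyl ethers and avoids aqueous acid, so that the C7 stereocentre should survive.

Step 10
Reactants: 18 prop-2-yn-1-ol
Product: 20 (2Z)-3-iodo-2-methylprop-2-en-1-ol, via alkenylmagnesium alkoxide 19 (not isolated)
Conditions: MeMgBr (2.5 equiv), CuI (10 mol%), Et2O, −10 °C to rt; then I2, −10 °C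
Reagents that add atoms: methylmagnesium bromide (C[Mg]Br); iodine (I-I)
Why: copper-catalysed anti-carbomagnesiation of the propargylic alkoxide should give a chelated alkenylmagnesium whose iodinolysis with retention fixes iodine cis to the CH2OH carbon, which is the later Z-C4=C5 geometry.

Step 11
Reactants: 20 (2Z)-3-iodo-2-methylprop-2-en-1-ol
Product: 21 (2Z)-3-iodo-2-methylprop-2-enal
Conditions: MnO2, CH2Cl2, rt, dark
Reagents that add atoms: none
Why: allylic oxidation with manganese dioxide under neutral conditions, chosen to keep the Z geometry of the sensitive β-iodo enal.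

Step 12
Reactants: 21 (2Z)-3-iodo-2-methylprop-2-enal
Product: 22 (1Z)-1-iodo-2-methylbut-1-en-3-yne
Conditions: (trimethylsilyl)diazomethane, LiN(iPr)2, THF, −78 °C to rt
Reagents that add atoms: (trimethylsilyl)diazomethane (C[Si](C)(C)C=[N+]=[N-])
Why: Colvin rearrangement, in which the lithiated silyldiazomethane adds to the aldehyde and Peterson elimination with loss of N2 gives an alkylidene carbene that shifts hydrogen to the terminal alkyne, without touching the alkenyl iodide.

Step 13
Reactants: 17 bis-silyl aldehyde; 22 (1Z)-1-iodo-2-methylbut-1-en-3-yne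
Product: 25 bis-silyl enyne lactone (trans-4,5-disubstituted 3-methylideneoxolan-2-one), via alkenylchromium species 23 (not isolated), via hydroxy ester 24 (not isolated)
Conditions: CrCl2 (6 equiv), NiCl2 (2 mol%), DMSO, rt; then PPTS, toluene, 50 °C
Reagents that add atoms: none
Why: Nozaki–Hiyama–Kishi alkenylation with retention of the Z geometry, in which the non-basic alkenylchromium should add to the C6 aldehyde anti to the large C8 branch (Felkin–Anh, reinforced by the 1,3-anti preference of the β-silyloxy group) to set C6, followed by acid-catalysed lactonisation onto the methyl ester to the trans γ-lactone.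

Step 14
Reactants: 25 bis-silyl enyne lactone
Product: 26 enyne lactone alcohol (free C1 hydroxyl)
Conditions: HF·pyridine, pyridine, THF, 0 °C
Reagents that add atoms: none
Why: fluoride-mediated desilylation, which should be selective for the primary silyl ether over the hindered secondary one at C8.

Step 15
Reactants: 26 enyne lactone alcohol
Product: 27 iodoalkyne alcohol
Conditions: N-iodosuccinimide, AgNO3 (10 mol%), acetone, rt
Reagents that add atoms: N-iodosuccinimide (O=C1CCC(=O)N1I)
Why: silver-catalysed electrophilic iodination of the terminal alkyne through the silver acetylide.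

Step 16
Reactants: 27 iodoalkyne alcohol
Product: 28 iodoalkyne aldehyde
Conditions: Dess–Martin periodinane, NaHCO3, CH2Cl2, rt
Reagents that add atoms: none
Why: Dess–Martin oxidation of the primary alcohol to the non-enolisable α-alkoxy aldehyde C1 under buffered conditions.

Step 17
Reactants: 28 iodoalkyne aldehyde
Product: 30 macrocyclic ynol (ten-membered ring, both C1 epimers), via alkynylchromium species 29 (not isolated)
Conditions: CrCl2 (10 equiv), NiCl2 (5 mol%), THF, 1 mM (syringe pump), rt
Reagents that add atoms: none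
Why: Divalent chromium (with catalytic NiCl2) reductively metalates the C(sp)–I bond to a trivalent alkynylchromium, which adds to the tethered α-alkoxy aldehyde (intramolecular Nozaki–Hiyama–Kishi alkynylation). The closest known reaction type is the CrCl2/NiCl2 iodoalkyne–aldehyde closure used for nine- and ten-membered enediyne rings. The ten-membered carbocycle closes in a 10-exo-trig mode at the C1 carbonyl, with C2 as the nucleophile. The only new stereocentre, the C1 carbinol, is uncontrolled and is erased by the oxidation in step 18. The step needs ring closure to win over oligomerisation and over any attack on the lactone or the acrylate; high dilution, the aldehyde-selective organochromium and the pre-folding by the Z-C4=C5 alkene (C3 and C6 cis), the trans-fused lactone and the C9/C10 dioxolane should secure this.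

Step 18
Reactants: 30 macrocyclic ynol
Product: 31 macrocyclic ynone
Conditions: Dess–Martin periodinane, NaHCO3, CH2Cl2, 0 °C
Reagents that add atoms: none
Why: Dess–Martin oxidation, which converts both C1 epimers into the single cross-conjugated ynone.

Step 19
Reactants: 31 macrocyclic ynone
Product: 32 furanone alcohol (free C9 hydroxyl, TBS ether on O8)
Conditions: (Ph3P)AuNTf2 (5 mol%), H2O (3 equiv), CH2Cl2, rt
Reagents that add atoms: none
Why: Proposed new method: cationic monovalent gold activates the C2≡C3 bond of the ynone, the acetonide oxygen on C10 attacks C3 in a 5-endo-dig mode (a fused 5/5 oxonium, whereas attack by O9 would need a bridged bicycle), the oxonium collapses to a 2-propyl oxocarbenium ion on O9 that water hydrolyses to acetone and the free C9 hydroxyl, and protodeauration gives the furanone; the closest known reaction types are the gold-catalysed cycloisomerisation of free α'-hydroxy ynones to 3(2H)-furanones and gold-catalysed alkyne hydroalkoxylation by acetonide oxygens with loss of acetone.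

Step 20
Reactants: 33 diphenyl phosphite; 34 tert-butyl 2-bromopropanoate
Product: 35 tert-butyl 2-(diphenoxyphosphoryl)propanoate
Conditions: NaH, THF, 0 °C to rt
Reagents that add atoms: none
Why: Michaelis–Becker reaction, in which sodium diphenyl phosphite displaces bromide from the activated α-bromo ester.

Step 21
Reactants: 35 tert-butyl 2-(diphenoxyphosphoryl)propanoate; 36 2-oxoethyl acetate
Product: 37 tert-butyl (2Z)-4-acetoxy-2-methylbut-2-enoate
Conditions: 35, NaH, THF, −78 °C; then 36, −78 to 0 °C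
Reagents that add atoms: none
Why: Horner–Wadsworth–Emmons olefination in its Z-selective diaryl phosphonate variant (Ando), which should place the CH2OAc carbon cis to the ester.

Step 22
Reactants: 37 tert-butyl (2Z)-4-acetoxy-2-methylbut-2-enoate
Product: 38 (2Z)-4-acetoxy-2-methylbut-2-enoic acid
Conditions: CF3CO2H, CH2Cl2, 0 °C
Reagents that add atoms: none
Why: acidolysis of the tert-butyl ester with loss of 2-methylpropene, which should leave the acetate and the Z geometry.

Step 23
Reactants: 32 furanone alcohol; 38 (2Z)-4-acetoxy-2-methylbut-2-enoic acid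
Product: 40 silyl-protected target, via mixed anhydride 39 (not isolated)
Conditions: 38, 2,4,6-trichlorobenzoyl chloride, Et3N, toluene, rt; then 32, DMAP, rt
Reagents that add atoms: none
Why: Yamaguchi esterification, in which the mixed anhydride acylates the only free hydroxyl (C9) under DMAP catalysis, a method known to esterify hindered alcohols with angelate-type acids without Z to E isomerisation.

Step 24
Reactants: 40 silyl-protected target
Product: 41 target CNP0523348.1
Conditions: HF·pyridine, pyridine, THF, 0 °C to rt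
Reagents that add atoms: none
Why: fluoride-mediated cleavage of the secondary silyl ether on O8 under buffered conditions that the two Michael acceptors, the acetate and the Z-enoate should tolerate.

## Compound list

1 | (4S)-2,2-dimethyl-1,3-dioxolane-4-carbaldehyde ((S)-glyceraldehyde acetonide) | O=C[C@@H]1COC(C)(C)O1 | starting material
2 | ethyl 2-[bis(2,2,2-trifluoroethoxy)phosphoryl]propanoate | CCOC(=O)C(C)P(=O)(OCC(F)(F)F)OCC(F)(F)F | starting material
3 | ethyl (2Z)-3-[(4R)-2,2-dimethyl-1,3-dioxolan-4-yl]-2-methylprop-2-enoate | CCOC(=O)/C(C)=C\[C@@H]1COC(C)(C)O1 | intermediate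
4 | ethyl (2S,3S)-3-[(4S)-2,2-dimethyl-1,3-dioxolan-4-yl]-2,3-dihydroxy-2-methylpropanoate | CCOC(=O)[C@@](C)(O)[C@@H](O)[C@@H]1COC(C)(C)O1 | intermediate
5 | ethyl (4S,5S)-5-[(4S)-2,2-dimethyl-1,3-dioxolan-4-yl]-2,2,4-trimethyl-1,3-dioxolane-4-carboxylate | CCOC(=O)[C@@]1(C)OC(C)(C)O[C@H]1[C@@H]2COC(C)(C)O2 | intermediate
6 | [(4R,5S)-5-[(4S)-2,2-dimethyl-1,3-dioxolan-4-yl]-2,2,4-trimethyl-1,3-dioxolan-4-yl]methanol | OC[C@@]1(C)OC(C)(C)O[C@H]1[C@@H]2COC(C)(C)O2 | intermediate
7 | triol: (1S)-1-[(4S,5R)-5-(hydroxymethyl)-2,2,5-trimethyl-1,3-dioxolan-4-yl]ethane-1,2-diol | OC[C@@]1(C)OC(C)(C)O[C@H]1[C@@H](O)CO | intermediate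
8 | hydroxy aldehyde: (4R,5R)-5-(hydroxymethyl)-2,2,5-trimethyl-1,3-dioxolane-4-carbaldehyde | OC[C@@]1(C)OC(C)(C)O[C@H]1C=O | intermediate
9 | lactol: (3aR,6aR)-2,2,6a-trimethyltetrahydrofuro[3,4-d][1,3]dioxol-4-ol, both anomers | OC1OC[C@@]2(C)OC(C)(C)O[C@@H]12 | intermediate
10 | 2,2-dimethoxyacetaldehyde | COC(OC)C=O | starting material
11 | methyl acrylate | C=CC(=O)OC | starting material
12 | methyl 3-hydroxy-4,4-dimethoxy-2-methylidenebutanoate, racemic | COC(OC)C(O)C(=C)C(=O)OC | intermediate
13 | methyl (2Z)-2-(bromomethyl)-4,4-dimethoxybut-2-enoate | COC(OC)/C=C(\CBr)C(=O)OC | intermediate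
14 | allylindium species, drawn as [(2Z)-4,4-dimethoxy-2-(methoxycarbonyl)but-2-en-1-yl]indium dibromide | COC(OC)/C=C(\C[In](Br)Br)C(=O)OC | intermediate
15 | methyl (3R,4S)-3-(dimethoxymethyl)-4-hydroxy-4-[(4S,5R)-5-(hydroxymethyl)-2,2,5-trimethyl-1,3-dioxolan-4-yl]-2-methylidenebutanoate | COC(=O)C(=C)[C@@H](C(OC)OC)[C@H](O)[C@@H]1OC(C)(C)O[C@]1(C)CO | intermediate
16 | bis-silyl acetal: methyl (3R,4S)-4-[(tert-butyldimethylsilyl)oxy]-4-[(4S,5R)-5-{[(tert-butyldimethylsilyl)oxy]methyl}-2,2,5-trimethyl-1,3-dioxolan-4-yl]-3-(dimethoxymethyl)-2-methylidenebutanoate | COC(=O)C(=C)[C@@H](C(OC)OC)[C@H](O[Si](C)(C)C(C)(C)C)[C@@H]1OC(C)(C)O[C@]1(C)CO[Si](C)(C)C(C)(C)C | intermediate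
17 | bis-silyl aldehyde: methyl (3R,4S)-4-[(tert-butyldimethylsilyl)oxy]-4-[(4S,5R)-5-{[(tert-butyldimethylsilyl)oxy]methyl}-2,2,5-trimethyl-1,3-dioxolan-4-yl]-3-formyl-2-methylidenebutanoate | COC(=O)C(=C)[C@@H](C=O)[C@H](O[Si](C)(C)C(C)(C)C)[C@@H]1OC(C)(C)O[C@]1(C)CO[Si](C)(C)C(C)(C)C | intermediate
18 | prop-2-yn-1-ol | C#CCO | starting material
19 | alkenylmagnesium alkoxide: bromomagnesium (2Z)-3-(bromomagnesio)-2-methylprop-2-en-1-olate | Br[Mg]OC/C(C)=C\[Mg]Br | intermediate
20 | (2Z)-3-iodo-2-methylprop-2-en-1-ol | OC/C(C)=C\I | intermediate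
21 | (2Z)-3-iodo-2-methylprop-2-enal | O=C/C(C)=C\I | intermediate
22 | (1Z)-1-iodo-2-methylbut-1-en-3-yne | C#C/C(C)=C\I | intermediate
23 | alkenylchromium species: [(1Z)-2-methylbut-1-en-3-yn-1-yl]chromium dichloride | C#C/C(C)=C\[Cr](Cl)Cl | intermediate
24 | hydroxy ester: methyl (3S,4S)-4-[(tert-butyldimethylsilyl)oxy]-4-[(4S,5R)-5-{[(tert-butyldimethylsilyl)oxy]methyl}-2,2,5-trimethyl-1,3-dioxolan-4-yl]-3-[(1R,2Z)-1-hydroxy-3-methylpent-2-en-4-yn-1-yl]-2-methylidenebutanoate | COC(=O)C(=C)[C@@H]([C@H](O)/C=C(/C)C#C)[C@H](O[Si](C)(C)C(C)(C)C)[C@@H]1OC(C)(C)O[C@]1(C)CO[Si](C)(C)C(C)(C)C | intermediate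
25 | bis-silyl enyne lactone: (4S,5R)-4-{(S)-[(tert-butyldimethylsilyl)oxy][(4S,5R)-5-{[(tert-butyldimethylsilyl)oxy]methyl}-2,2,5-trimethyl-1,3-dioxolan-4-yl]methyl}-3-methylidene-5-[(1Z)-2-methylbut-1-en-3-yn-1-yl]oxolan-2-one | C=C1C(=O)O[C@H](/C=C(/C)C#C)[C@H]1[C@H](O[Si](C)(C)C(C)(C)C)[C@@H]2OC(C)(C)O[C@]2(C)CO[Si](C)(C)C(C)(C)C | intermediate
26 | enyne lactone alcohol: (4S,5R)-4-{(S)-[(tert-butyldimethylsilyl)oxy][(4S,5R)-5-(hydroxymethyl)-2,2,5-trimethyl-1,3-dioxolan-4-yl]methyl}-3-methylidene-5-[(1Z)-2-methylbut-1-en-3-yn-1-yl]oxolan-2-one | C=C1C(=O)O[C@H](/C=C(/C)C#C)[C@H]1[C@H](O[Si](C)(C)C(C)(C)C)[C@@H]2OC(C)(C)O[C@]2(C)CO | intermediate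
27 | iodoalkyne alcohol: (4S,5R)-4-{(S)-[(tert-butyldimethylsilyl)oxy][(4S,5R)-5-(hydroxymethyl)-2,2,5-trimethyl-1,3-dioxolan-4-yl]methyl}-5-[(1Z)-4-iodo-2-methylbut-1-en-3-yn-1-yl]-3-methylideneoxolan-2-one | C=C1C(=O)O[C@H](/C=C(/C)C#CI)[C@H]1[C@H](O[Si](C)(C)C(C)(C)C)[C@@H]2OC(C)(C)O[C@]2(C)CO | intermediate
28 | iodoalkyne aldehyde: (4S,5S)-5-[(S)-[(tert-butyldimethylsilyl)oxy]{(2R,3S)-2-[(1Z)-4-iodo-2-methylbut-1-en-3-yn-1-yl]-4-methylidene-5-oxooxolan-3-yl}methyl]-2,2,4-trimethyl-1,3-dioxolane-4-carbaldehyde | C=C1C(=O)O[C@H](/C=C(/C)C#CI)[C@H]1[C@H](O[Si](C)(C)C(C)(C)C)[C@@H]2OC(C)(C)O[C@]2(C)C=O | intermediate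
29 | alkynylchromium species: the alkynylchromium dichloride formed from 28 at C2 | C=C1C(=O)O[C@H](/C=C(/C)C#C[Cr](Cl)Cl)[C@H]1[C@H](O[Si](C)(C)C(C)(C)C)[C@@H]2OC(C)(C)O[C@]2(C)C=O | intermediate
30 | macrocyclic ynol: (6R,7S,8S,9S,10R)-8-[(tert-butyldimethylsilyl)oxy]-1-hydroxy-9,10-(isopropylidenedioxy)germacra-4(Z),11(13)-dien-2-yn-12,6-olide, both C1 epimers | C=C1C(=O)O[C@@H]2/C=C(/C)C#CC(O)[C@@]3(C)OC(C)(C)O[C@H]3[C@@H](O[Si](C)(C)C(C)(C)C)[C@@H]12 | intermediate
31 | macrocyclic ynone: (6R,7S,8S,9S,10S)-8-[(tert-butyldimethylsilyl)oxy]-9,10-(isopropylidenedioxy)-1-oxogermacra-4(Z),11(13)-dien-2-yn-12,6-olide | C=C1C(=O)O[C@@H]2/C=C(/C)C#CC(=O)[C@@]3(C)OC(C)(C)O[C@H]3[C@@H](O[Si](C)(C)C(C)(C)C)[C@@H]12 | intermediate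
32 | furanone alcohol: (6R,7S,8S,9S,10S)-8-[(tert-butyldimethylsilyl)oxy]-9-hydroxy-1-oxo-3,10-epoxygermacra-2,4(Z),11(13)-trien-12,6-olide | C=C1C(=O)O[C@@H]2/C=C(/C)C3=CC(=O)[C@@](C)(O3)[C@@H](O)[C@@H](O[Si](C)(C)C(C)(C)C)[C@@H]12 | intermediate
33 | diphenyl phosphite | O=[PH](Oc1ccccc1)Oc1ccccc1 | starting material
34 | tert-butyl 2-bromopropanoate | CC(Br)C(=O)OC(C)(C)C | starting material
35 | tert-butyl 2-(diphenoxyphosphoryl)propanoate | CC(C(=O)OC(C)(C)C)P(=O)(Oc1ccccc1)Oc1ccccc1 | intermediate
36 | 2-oxoethyl acetate | CC(=O)OCC=O | starting material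
37 | tert-butyl (2Z)-4-acetoxy-2-methylbut-2-enoate | CC(=O)OC/C=C(/C)C(=O)OC(C)(C)C | intermediate
38 | (2Z)-4-acetoxy-2-methylbut-2-enoic acid | CC(=O)OC/C=C(/C)C(=O)O | intermediate
39 | mixed anhydride: (2Z)-4-acetoxy-2-methylbut-2-enoic 2,4,6-trichlorobenzoic anhydride | CC(=O)OC/C=C(/C)C(=O)OC(=O)c1c(Cl)cc(Cl)cc1Cl | intermediate
40 | silyl-protected target: (6R,7S,8S,9S,10S)-9-{[(2Z)-4-acetoxy-2-methylbut-2-enoyl]oxy}-8-[(tert-butyldimethylsilyl)oxy]-1-oxo-3,10-epoxygermacra-2,4(Z),11(13)-trien-12,6-olide | C=C1C(=O)O[C@@H]2/C=C(/C)C3=CC(=O)[C@@](C)(O3)[C@@H](OC(=O)/C(C)=C\COC(C)=O)[C@@H](O[Si](C)(C)C(C)(C)C)[C@@H]12 | intermediate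
41 | target CNP0523348.1: (6R,7R,8S,9S,10S)-9-{[(2Z)-4-acetoxy-2-methylbut-2-enoyl]oxy}-8-hydroxy-1-oxo-3,10-epoxygermacra-2,4(Z),11(13)-trien-12,6-olide | C=C1C(=O)O[C@@H]2/C=C(/C)C3=CC(=O)[C@@](C)(O3)[C@@H](OC(=O)/C(C)=C\COC(C)=O)[C@@H](O)[C@@H]12 | target

## Step count and risks

Total step count: 24. Longest linear sequence: 16 steps (steps 1–5, 8, 9, 13–19, 23, 24).

Steps most likely to fail:

1. Step 19 (proposed new method). The acetonide may be hydrolysed before the cyclisation; the secondary C9 hydroxyl could then add to C3 in a 6-endo mode, or water could add to the gold-activated ynone. The fallback uses known chemistry and sets out from ynone 31. The acetonide is hydrolysed with aqueous acetic acid to the dihydroxy ynone F1. Its secondary C9 hydroxyl is acylated at once, in preference to the tertiary one, with acid 38 under Yamaguchi conditions to give the hydroxy ynone ester F2. The remaining tertiary C10 hydroxyl of this free α'-hydroxy ynone is closed by the established AuCl3-catalysed 5-endo-dig cycloisomerisation, which gives 40 and rejoins the route before step 24.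

2. Step 17 (key step). Intermolecular addition to oligomers, or protonolysis of the alkynylchromium species with reductive loss of iodine, may outpace closure of the strained ten-membered ring. The fallback sets out from alcohol 26, which is oxidised with Dess–Martin periodinane to the alkynyl aldehyde F3. The terminal alkyne is then metalated reversibly and without a reductant by Zn(OTf)2 and Et3N (Carreira alkynylation) at high dilution. The zinc acetylide adds to the C1 aldehyde to give 30, where the route is rejoined.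

3. Step 13. Aldehyde 17 may enolise toward the cross-conjugated dienol (loss of configuration at C7, migration of the exocyclic double bond) or lose the C8 silyloxy group by β-elimination before the alkenylchromium adds; facial selectivity at C6 may also be poor. The fallback sets out from 16, isolated after the silylation stage of step 9. Conjugate addition of thiophenol (Et3N) masks the acrylate as the β-phenylthio ester F4, which removes the vinylogous acidity of the C7 hydrogen. Acetal cleavage as in step 9 gives the aldehyde F5. Nozaki–Hiyama–Kishi coupling with 22 gives the hydroxy ester F6 and, after lactonisation, the phenylthiomethyl lactone F7. Oxidation with m-chloroperbenzoic acid at −78 °C to the sulfoxide F8 and thermal syn-elimination restore the methylene lactone 25, where the route is rejoined.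

Further compounds
F1 | step 19 | dihydroxy ynone: (6R,7S,8S,9S,10S)-8-[(tert-butyldimethylsilyl)oxy]-9,10-dihydroxy-1-oxogermacra-4(Z),11(13)-dien-2-yn-12,6-olide | C=C1C(=O)O[C@@H]2/C=C(/C)C#CC(=O)[C@@](C)(O)[C@@H](O)[C@@H](O[Si](C)(C)C(C)(C)C)[C@@H]12
F2 | step 19 | hydroxy ynone ester: the 9-O-[(2Z)-4-acetoxy-2-methylbut-2-enoyl] derivative of F1 | C=C1C(=O)O[C@@H]2/C=C(/C)C#CC(=O)[C@@](C)(O)[C@@H](OC(=O)/C(C)=C\COC(C)=O)[C@@H](O[Si](C)(C)C(C)(C)C)[C@@H]12
F3 | step 17 | alkynyl aldehyde: the C1 aldehyde of 26 with a terminal alkyne | C=C1C(=O)O[C@H](/C=C(/C)C#C)[C@H]1[C@H](O[Si](C)(C)C(C)(C)C)[C@@H]2OC(C)(C)O[C@]2(C)C=O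
F4 | step 13 | β-phenylthio ester: thiophenol adduct of 16 at C13, both C11 epimers | COC(=O)C(CSc1ccccc1)[C@@H](C(OC)OC)[C@H](O[Si](C)(C)C(C)(C)C)[C@@H]2OC(C)(C)O[C@]2(C)CO[Si](C)(C)C(C)(C)C
F5 | step 13 | aldehyde from F4 (C6 formyl) | COC(=O)C(CSc1ccccc1)[C@@H](C=O)[C@H](O[Si](C)(C)C(C)(C)C)[C@@H]2OC(C)(C)O[C@]2(C)CO[Si](C)(C)C(C)(C)C
F6 | step 13 | hydroxy ester from F5 and 22 | COC(=O)C(CSc1ccccc1)[C@@H]([C@H](O)/C=C(/C)C#C)[C@H](O[Si](C)(C)C(C)(C)C)[C@@H]2OC(C)(C)O[C@]2(C)CO[Si](C)(C)C(C)(C)C
F7 | step 13 | phenylthiomethyl lactone: 25 with CH(CH2SPh) in place of C=CH2 | c3ccccc3SCC1C(=O)O[C@H](/C=C(/C)C#C)[C@H]1[C@H](O[Si](C)(C)C(C)(C)C)[C@@H]2OC(C)(C)O[C@]2(C)CO[Si](C)(C)C(C)(C)C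
F8 | step 13 | sulfoxide of F7 | O=S(c3ccccc3)CC1C(=O)O[C@H](/C=C(/C)C#C)[C@H]1[C@H](O[Si](C)(C)C(C)(C)C)[C@@H]2OC(C)(C)O[C@]2(C)CO[Si](C)(C)C(C)(C)C
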